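The earlier runs and the new flask are calculated with made-up constants; the scatter is artificial.

Time is the variable to keep. Write the rate as k·S·R, with S and R the substrate and reagent in the flask now, Sc and Rc their charges, and let k depend on the clock. Each target made uses one of each, so S − R stays at Sc − Rc, and

ln(S/R) = ln(Sc/Rc) + (Sc − Rc)·E

where E, the exposure, is the integral of k over time. That is the integrated second-order rate law with k(t) in place of a constant.

| setting | zeta | theta | gamma | delta |
|---|---|---|---|---|
| substrate | 150 mM | 75.0 mM | 300 mM | 690 mM |
| reagent | 225 mM | 150 mM | 225 mM | 225 mM |
| free catalyst | 0.750 mM | 0.750 mM | 0.750 mM | 0.750 mM |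
| time |  |  |  | 16 h |

| run | time / h | [substrate] / mM |
|---|---|---|
| zeta run | 0.64 | 89.5 |
| zeta run | 1.0 | 77.7 |
| zeta run | 1.6 | 65.8 |
| zeta run | 2.5 | 56.4 |
| zeta run | 4.0 | 47.7 |
| zeta run | 6.4 | 41.4 |
| zeta run | 10 | 36.5 |
| zeta run | 16 | 32.3 |
| theta run | 0.64 | 52.0 |
| theta run | 1.0 | 46.3 |
| theta run | 1.6 | 41.0 |
| theta run | 2.5 | 35.3 |
| theta run | 4.0 | 31.9 |
| theta run | 6.4 | 27.0 |
| theta run | 10 | 24.7 |
| theta run | 16 | 21.2 |
| gamma run | 0.64 | 194.0 |
| gamma run | 1.0 | 173.9 |
| gamma run | 1.6 | 158.2 |
| gamma run | 2.5 | 145.4 |
| gamma run | 4.0 | 133.5 |
| gamma run | 6.4 | 125.7 |
| gamma run | 10 | 119.4 |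
| gamma run | 16 | 113.5 |

(each reading ± 0.4 mM)

- the power of [reagent] that the first rate follows, about the charge of the zeta run; measure it at two percent of substrate made into target
- the power of [substrate] that the first rate follows, about the charge of the zeta run; measure it at two percent of substrate made into target (one fixed amount of target, the same in the runs compared)
- the theta run starts with 75.0 mM less of substrate and of reagent than the zeta run, and with no target. Compared where both hold the same amount of substrate, once fifteen percent of what the theta run was charged with has turned into target, is the theta run faster, slower or alike (within a tenth)?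
- substrate in the delta run at 16 h, as a share of the substrate charged
- which of these the readings show (nothing beyond the main steps / the substrate is lost by itself / the product decays / the catalyst dies in pairs)

- Overall: substrate + reagent -> target, with free catalyst as catalyst.
- Constant volume, constant temperature.
- "The second partner" is reagent.
- An order is taken over about fifteen percent of the charge, up and down.

From the last zeta reading, the exposure at 16 h stands at 0.0106 /mM. The last readings of the theta and gamma runs give 0.0109 /mM and 0.0106 /mM, although their charges differ. So I carry E to the delta run.

The bracket for the delta run is my own. Reagent is the limiting reagent there, 225 mM against 690 mM of substrate, so substrate stays above 465 mM. Reagent obeys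

R = Rc·exp(−∫k·S dt)

and in the delta run S lies between that floor and its charge. Putting each limit in turn for S:

share above 67.41%
share below 67.63%

The forecast gives orders 1 in reagent and 1 in substrate, the theta run faster, 67.5% for the delta run, and the catalyst dies in pairs, on the grounds of “second-order catalyst death”. Its 67.5% stands between my 67.4% and 67.6%.

The flask gives orders 1.0 and 1.0, the theta run faster, and the catalyst dies in pairs; substrate in the delta run at 16 h is 67.6% of its charge.

    2 free catalyst ⇌ catalyst dimer, settled at all times (544.0 /M)
    free catalyst + substrate + reagent → target + free catalyst (12020 /M²/h)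
    2 free catalyst → 2 spent catalyst (2671 /M/h)

The step from free catalyst to spent catalyst makes no difference to that share. Now carry 0.0106 /mM from the zeta run to the gamma run, where the rule gives S/R = 2.95. With S − R at 75.0 mM, substrate at 16 h comes to 113 mM, and the gamma run read 113.5 mM.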